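Retrosynthetic overview
Locants (bisabolane type): ring C1–C6 with C1 = ring CH2, C2/C3 = oxirane carbons (methyl on C3), C4 = C=O, C5 = ring C–O, C6 = ring CH carrying C7; C14 = methylene on C7; C8 = side-chain C–O; C9–C11 = prenyl unit. In these locants the target is (2S,3S,5S,6S,8R). Endgame: target ← double senecioylation of the C5,C8-diol ← C4 ketone ← hydroxyl-directed C2–C3 epoxidation of a cyclohexenol whose free C4–OH is cis to the C6 side chain and trans to O5.
Key disconnection: the C1–C6 ring bond of that cyclohexenol, formed by intramolecular attack of a 2-substituted allylsilane (C14–C7=C6) on a vinyl oxirane (C1=C2–C3(–O–)C4) of an acyclic precursor. One operation closes the only carbocycle, sets C6, places the C2=C3 and C7=C14 double bonds and frees O4. Enabling feature: in the cyclohexene ring C1–C6 is the central σ-bond of a 1,5-diene (C14=C7–C6–C1–C2=C3), so both carbons are allylic and the bond is the union of an allyl-cation equivalent (C1–C3, oxygen left on C4) with an allyl-anion equivalent (C6–C7–C14).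
Precursor: C5–C6 bond from a vinyllithium (vinyl iodide carrying C8, the silane and the prenyl group) and a Sharpless-derived epoxy aldehyde, C5 then set by oxidation and CBS reduction. The iodide comes from propargyl alcohol by carbomagnesiation/iodination, asymmetric allylboration (C8) and cross metathesis.
Ring order: auxiliary C3–C4 oxirane (step 2, opened in the key step) → cyclohexene ring (step 13) → C2–C3 oxirane (step 14).
Key step: step 13

Remark: the starting enynol is assumed to be the geometrically pure Z isomer. The sense of induction in steps 6 and 11 is assigned by analogy with benzaldehyde/alkenyl aldehydes and with alkenyl ketones, respectively.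

Step 1
Reactants: 1 (Z)-3-methylpent-2-en-4-yn-1-ol
Product: 2 (Z)-3-methylpenta-2,4-dien-1-ol
Conditions: H2 (1 atm), Pd/CaCO3 poisoned with Pb(OAc)2 (Lindlar catalyst), quinoline, EtOAc, 0 °C
Reagents that add atoms: none
Why: Lindlar semi-hydrogenation should stop at the alkene for the terminal alkyne and leave the trisubstituted Z double bond untouched, so the vinyl group stays cis to CH2OH.

Step 2
Reactants: 2 (Z)-3-methylpenta-2,4-dien-1-ol
Product: 3 [(2R,3S)-3-ethenyl-3-methyloxiran-2-yl]methanol
Conditions: Ti(OiPr)4 (10 mol %), D-(−)-diisopropyl tartrate (12 mol %), t-BuOOH (decane), 4 Å molecular sieves, CH2Cl2, −20 °C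
Reagents that add atoms: tert-butyl hydroperoxide, CC(C)(C)OO
Why: Sharpless asymmetric epoxidation touches only the allylic-alcohol double bond, and D-(−)-tartrate should deliver oxygen to the face antipodal to the nerol/L-(+)-tartrate case, fixing C4 (R) and the temporary C3 centre (S) with vinyl cis to the carbinol arm.

Step 3
Reactants: 3 [(2R,3S)-3-ethenyl-3-methyloxiran-2-yl]methanol
Product: 4 (2S,3S)-3-ethenyl-3-methyloxirane-2-carbaldehyde
Conditions: Dess–Martin periodinane, NaHCO3, CH2Cl2, 0 °C; used crude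
Reagents that add atoms: none
Why: Buffered Dess–Martin oxidation of a primary epoxy alcohol should give the aldehyde without opening the oxirane; the descriptor at C2 changes only through ligand priorities.

Step 4
Reactants: 5 prop-2-yn-1-ol
Product: 7 (E)-3-iodo-2-[(trimethylsilyl)methyl]prop-2-en-1-ol (iodine cis to CH2OH), via alkenylmagnesium chelate 6 (not isolated)
Conditions: Me3SiCH2MgCl (2.5 equiv), CuI (10 mol %), Et2O/THF, reflux; then I2, THF, −78 → 0 °C
Reagents that add atoms: (trimethylsilyl)methylmagnesium chloride, C[Si](C)(C)C[Mg]Cl; iodine, [I][I]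
Why: Copper-catalysed anti-carbomagnesiation of propargyl alcohol (Duboudin type) should place the silylmethyl group on the internal carbon and magnesium on the terminal carbon, held cis to CH2O by chelation, so iodinolysis with retention gives the defined vinyl iodide.

Step 5
Reactants: 7 (E)-3-iodo-2-[(trimethylsilyl)methyl]prop-2-en-1-ol
Product: 8 (E)-3-iodo-2-[(trimethylsilyl)methyl]prop-2-enal (iodine cis to CHO)
Conditions: Dess–Martin periodinane, NaHCO3, CH2Cl2, 0 °C, dark
Reagents that add atoms: none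
Why: Mild allylic oxidation under buffered, non-acidic conditions should preserve both the alkene geometry and the allylsilane.

Step 6
Reactants: 8 (E)-3-iodo-2-[(trimethylsilyl)methyl]prop-2-enal
Product: 9 (1E,3R)-1-iodo-2-[(trimethylsilyl)methyl]hexa-1,5-dien-3-ol
Conditions: 2-allyl-4,4,5,5-tetramethyl-1,3,2-dioxaborolane (1.3 equiv), (R)-3,3′-bis(2,4,6-triisopropylphenyl)-1,1′-binaphthyl-2,2′-diyl hydrogen phosphate [(R)-TRIP, 5 mol %], toluene, −30 °C
Reagents that add atoms: 2-allyl-4,4,5,5-tetramethyl-1,3,2-dioxaborolane, C=CCB1OC(C)(C)C(C)(C)O1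
Why: Chiral phosphoric acid-catalysed allylboration proceeds through a closed six-membered transition state, and (R)-TRIP is expected to direct allyl to the Re face as with aryl and alkenyl aldehydes, setting C8 as R.

Step 7
Reactants: 9 (1E,3R)-1-iodo-2-[(trimethylsilyl)methyl]hexa-1,5-dien-3-ol
Product: 10 (1E,3R)-1-iodo-6-methyl-2-[(trimethylsilyl)methyl]hepta-1,5-dien-3-ol
Conditions: second-generation Grubbs catalyst (3 mol %), 2-methylbut-2-ene (excess), CH2Cl2, 40 °C
Reagents that add atoms: 2-methylbut-2-ene, CC=C(C)C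
Why: Olefin cross metathesis should convert only the monosubstituted alkene into the prenyl group, since the trisubstituted iodo-alkene is inert to the catalyst and no stereocentre is touched.

Step 8
Reactants: 10 (1E,3R)-1-iodo-6-methyl-2-[(trimethylsilyl)methyl]hepta-1,5-dien-3-ol
Product: 11 tert-butyl({(1E,3R)-1-iodo-6-methyl-2-[(trimethylsilyl)methyl]hepta-1,5-dien-3-yl}oxy)dimethylsilane
Conditions: TBSCl, imidazole, DMF, rt
Reagents that add atoms: tert-butyldimethylsilyl chloride, CC(C)(C)[Si](C)(C)Cl
Why: Standard silylation masks O8 as a bulky, non-participating ether that survives the organolithium, hydride and Lewis-acid steps.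

Step 9
Reactants: 11 tert-butyl({(1E,3R)-1-iodo-6-methyl-2-[(trimethylsilyl)methyl]hepta-1,5-dien-3-yl}oxy)dimethylsilane; 4 (2S,3S)-3-ethenyl-3-methyloxirane-2-carbaldehyde
Product: 13 (1R,2E,4R)-4-[(tert-butyldimethylsilyl)oxy]-1-[(2R,3S)-3-ethenyl-3-methyloxiran-2-yl]-7-methyl-3-[(trimethylsilyl)methyl]octa-2,6-dien-1-ol (expected major epimer, accompanied by its C1 epimer 15), via vinyllithium 12 (not isolated)
Conditions: t-BuLi (2.05 equiv), Et2O, −78 °C, 15 min; then 4, −78 °C
Reagents that add atoms: none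
Why: Iodine–lithium exchange with retention of alkene geometry is followed by 1,2-addition to the aldehyde, which forms the C5–C6 bond; Felkin–Anh attack anti to the oxirane C–O bond should favour the (1R) epimer, but both epimers are oxidised in step 10, and cold ether should suppress 1,4-silyl migration to the carbanion.

Step 10
Reactants: 13 (1R,2E,4R)-4-[(tert-butyldimethylsilyl)oxy]-1-[(2R,3S)-3-ethenyl-3-methyloxiran-2-yl]-7-methyl-3-[(trimethylsilyl)methyl]octa-2,6-dien-1-ol (epimer mixture)
Product: 14 (2E,4R)-4-[(tert-butyldimethylsilyl)oxy]-1-[(2S,3S)-3-ethenyl-3-methyloxiran-2-yl]-7-methyl-3-[(trimethylsilyl)methyl]octa-2,6-dien-1-one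
Conditions: Dess–Martin periodinane, NaHCO3, CH2Cl2, 0 °C
Reagents that add atoms: none
Why: Dess–Martin oxidation converges both carbinol epimers on one enone without touching the oxirane or the allylsilane.

Step 11
Reactants: 14 (2E,4R)-4-[(tert-butyldimethylsilyl)oxy]-1-[(2S,3S)-3-ethenyl-3-methyloxiran-2-yl]-7-methyl-3-[(trimethylsilyl)methyl]octa-2,6-dien-1-one
Product: 15 (1S,2E,4R)-4-[(tert-butyldimethylsilyl)oxy]-1-[(2R,3S)-3-ethenyl-3-methyloxiran-2-yl]-7-methyl-3-[(trimethylsilyl)methyl]octa-2,6-dien-1-ol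
Conditions: (S)-2-methyl-CBS-oxazaborolidine (1.0 equiv), catecholborane (1.5 equiv), toluene, −78 °C
Reagents that add atoms: none
Why: Corey–Bakshi–Shibata 1,2-reduction with the alkenyl group as the large substituent should give the (1S) carbinol (C5, S), reinforced by the Felkin–Anh preference of the epoxy ketone, so O5 ends syn (threo) to O4.

Step 12
Reactants: 15 (1S,2E,4R)-4-[(tert-butyldimethylsilyl)oxy]-1-[(2R,3S)-3-ethenyl-3-methyloxiran-2-yl]-7-methyl-3-[(trimethylsilyl)methyl]octa-2,6-dien-1-ol
Product: 16 (1S,2E,4R)-1,4-bis[(tert-butyldimethylsilyl)oxy]-1-[(2R,3S)-3-ethenyl-3-methyloxiran-2-yl]-7-methyl-3-[(trimethylsilyl)methyl]octa-2,6-diene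
Conditions: TBSCl, imidazole, DMAP (cat.), DMF, rt
Reagents that add atoms: tert-butyldimethylsilyl chloride, CC(C)(C)[Si](C)(C)Cl
Why: Silylation under basic, non-Lewis-acidic conditions blocks O5, which would otherwise cyclise onto C1, without triggering the oxirane.

Step 13
Reactants: 16 (1S,2E,4R)-1,4-bis[(tert-butyldimethylsilyl)oxy]-1-[(2R,3S)-3-ethenyl-3-methyloxiran-2-yl]-7-methyl-3-[(trimethylsilyl)methyl]octa-2,6-diene
Product: 17 (1S,5S,6S)-6-[(tert-butyldimethylsilyl)oxy]-5-{(3R)-3-[(tert-butyldimethylsilyl)oxy]-6-methylhepta-1,5-dien-2-yl}-2-methylcyclohex-2-en-1-ol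
Conditions: BF3·OEt2 (1.2 equiv), 2,6-di-tert-butyl-4-methylpyridine (0.3 equiv), CH2Cl2 (0.005 M), −78 °C; aq. NaHCO3
Reagents that add atoms: none
Why: Proposed new method: BF3 bound to the oxirane oxygen weakens the tertiary allylic C3–O bond so that the vinyl oxirane acts as a 4-oxido allyl cation, which the 2-substituted allylsilane attacks through its γ-carbon C6 at the unsubstituted terminus C1 (SE2′ at the silane, SN2′ at the oxirane), after which the β-silyl cation at C7 loses silicon to leave the C7=C14 methylene and O4 as the borate of the allylic alcohol. The closest known reaction type is the Lewis-acid epoxide-initiated, allylsilane-terminated cation–olefin cyclisation (intramolecular Sakurai-type epoxy-allylsilane cyclisation), here run in the vinylogous mode that mirrors the linalyl-to-terpinyl closure of a 3-methylallyl cation. The cyclohexene ring closes 6-exo with respect to the C6=C7 bond and endo with respect to the allyl unit, so that C2=C3 ends inside the ring, and the cis placement of vinyl and C5 on the oxirane holds C1 within reach of C6. C6, the only new stereocentre, should be set by a chair-like transition state with the C5 silyloxy group equatorial and C5–H eclipsing the allylsilane plane (allylic 1,3-strain against C8), which puts the C6–C7 bond trans to O5 and cis to O4, while C4 keeps its oxygen with unchanged configuration. The step needs attack at C1 and C–C bond formation ahead of hydride shift, proton loss or oxygen participation: bonding to C3 or C4 would give four- or three-membered rings, the silyl ethers are poor neighbouring groups, the hindered pyridine removes adventitious acid, and the allylsilane is the strongest π-nucleophile in the molecule.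

Step 14
Reactants: 17 (1S,5S,6S)-6-[(tert-butyldimethylsilyl)oxy]-5-{(3R)-3-[(tert-butyldimethylsilyl)oxy]-6-methylhepta-1,5-dien-2-yl}-2-methylcyclohex-2-en-1-ol
Product: 18 (1R,2R,3S,4S,6S)-3-[(tert-butyldimethylsilyl)oxy]-4-{(3R)-3-[(tert-butyldimethylsilyl)oxy]-6-methylhepta-1,5-dien-2-yl}-1-methyl-7-oxabicyclo[4.1.0]heptan-2-ol
Conditions: VO(acac)2 (5 mol %), t-BuOOH (decane), CH2Cl2, 0 °C → rt
Reagents that add atoms: tert-butyl hydroperoxide, CC(C)(C)OO
Why: Vanadium-catalysed hydroxyl-directed epoxidation of the cyclic allylic alcohol should deliver oxygen syn to C4–OH, that is cis to the C6 side chain and trans to O5, setting C2 and C3 while leaving the prenyl and 1,1-disubstituted alkenes untouched.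

Step 15
Reactants: 18 (1R,2R,3S,4S,6S)-3-[(tert-butyldimethylsilyl)oxy]-4-{(3R)-3-[(tert-butyldimethylsilyl)oxy]-6-methylhepta-1,5-dien-2-yl}-1-methyl-7-oxabicyclo[4.1.0]heptan-2-ol
Product: 19 (1S,3S,4S,6S)-3-[(tert-butyldimethylsilyl)oxy]-4-{(3R)-3-[(tert-butyldimethylsilyl)oxy]-6-methylhepta-1,5-dien-2-yl}-1-methyl-7-oxabicyclo[4.1.0]heptan-2-one
Conditions: Dess–Martin periodinane, NaHCO3, CH2Cl2, 0 °C → rt
Reagents that add atoms: none
Why: Neutral Dess–Martin oxidation of the epoxy alcohol should give the α,β-epoxy ketone without epimerising C5 or opening the oxirane.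

Step 16
Reactants: 19 (1S,3S,4S,6S)-3-[(tert-butyldimethylsilyl)oxy]-4-{(3R)-3-[(tert-butyldimethylsilyl)oxy]-6-methylhepta-1,5-dien-2-yl}-1-methyl-7-oxabicyclo[4.1.0]heptan-2-one
Product: 20 (1S,3S,4S,6S)-3-hydroxy-4-[(3R)-3-hydroxy-6-methylhepta-1,5-dien-2-yl]-1-methyl-7-oxabicyclo[4.1.0]heptan-2-one
Conditions: HF·pyridine buffered with excess pyridine, THF, 0 °C → rt
Reagents that add atoms: none
Why: Buffered fluoride desilylation should remove both silyl ethers under conditions too weakly acidic and too weakly basic to open the epoxy ketone, add HF to the prenyl alkene or epimerise C5.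

Step 17
Reactants: 20 (1S,3S,4S,6S)-3-hydroxy-4-[(3R)-3-hydroxy-6-methylhepta-1,5-dien-2-yl]-1-methyl-7-oxabicyclo[4.1.0]heptan-2-one
Product: 21 (1S,3S,4S,6S)-1-methyl-4-{(3R)-6-methyl-3-[(3-methylbut-2-enoyl)oxy]hepta-1,5-dien-2-yl}-2-oxo-7-oxabicyclo[4.1.0]heptan-3-yl 3-methylbut-2-enoate (target)
Conditions: 3-methylbut-2-enoyl chloride (3 equiv), pyridine, DMAP (0.2 equiv), CH2Cl2, 0 °C → rt
Reagents that add atoms: 3-methylbut-2-enoyl chloride, CC(C)=CC(Cl)=O
Why: DMAP-catalysed acylation esterifies both secondary hydroxyls with the same acid in one operation, the weak base and low temperature limiting deconjugation of the senecioyl unit and epimerisation at C5.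

Compound list
1 | (Z)-3-methylpent-2-en-4-yn-1-ol | C#C/C(C)=C\CO | starting material
2 | (Z)-3-methylpenta-2,4-dien-1-ol | C=C/C(C)=C\CO | intermediate
3 | [(2R,3S)-3-ethenyl-3-methyloxiran-2-yl]methanol | C=C[C@]1(C)O[C@@H]1CO | intermediate
4 | (2S,3S)-3-ethenyl-3-methyloxirane-2-carbaldehyde | C=C[C@]1(C)O[C@@H]1C=O | intermediate
5 | prop-2-yn-1-ol | C#CCO | starting material
6 | alkenylmagnesium chelate ClMg–CH=C(CH2SiMe3)–CH2OMgCl (Mg cis to CH2O) | Cl[Mg]/C=C(/C[Si](C)(C)C)CO[Mg]Cl | intermediate (not isolated)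
7 | (E)-3-iodo-2-[(trimethylsilyl)methyl]prop-2-en-1-ol (I cis to CH2OH) | I/C=C(/C[Si](C)(C)C)CO | intermediate
8 | (E)-3-iodo-2-[(trimethylsilyl)methyl]prop-2-enal (I cis to CHO) | I/C=C(/C[Si](C)(C)C)C=O | intermediate
9 | (1E,3R)-1-iodo-2-[(trimethylsilyl)methyl]hexa-1,5-dien-3-ol | I/C=C(/C[Si](C)(C)C)[C@H](O)CC=C | intermediate
10 | (1E,3R)-1-iodo-6-methyl-2-[(trimethylsilyl)methyl]hepta-1,5-dien-3-ol | I/C=C(/C[Si](C)(C)C)[C@H](O)CC=C(C)C | intermediate
11 | tert-butyl({(1E,3R)-1-iodo-6-methyl-2-[(trimethylsilyl)methyl]hepta-1,5-dien-3-yl}oxy)dimethylsilane | I/C=C(/C[Si](C)(C)C)[C@H](O[Si](C)(C)C(C)(C)C)CC=C(C)C | intermediate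
12 | vinyllithium from 11 (Li in place of I, geometry retained) | [Li]/C=C(/C[Si](C)(C)C)[C@H](O[Si](C)(C)C(C)(C)C)CC=C(C)C | intermediate (not isolated)
13 | (1R,2E,4R)-4-[(tert-butyldimethylsilyl)oxy]-1-[(2R,3S)-3-ethenyl-3-methyloxiran-2-yl]-7-methyl-3-[(trimethylsilyl)methyl]octa-2,6-dien-1-ol (expected major C1 epimer; minor epimer is 15) | C=C[C@]1(C)O[C@@H]1[C@H](O)/C=C(/C[Si](C)(C)C)[C@H](O[Si](C)(C)C(C)(C)C)CC=C(C)C | intermediate
14 | (2E,4R)-4-[(tert-butyldimethylsilyl)oxy]-1-[(2S,3S)-3-ethenyl-3-methyloxiran-2-yl]-7-methyl-3-[(trimethylsilyl)methyl]octa-2,6-dien-1-one | C=C[C@]1(C)O[C@@H]1C(=O)/C=C(/C[Si](C)(C)C)[C@H](O[Si](C)(C)C(C)(C)C)CC=C(C)C | intermediate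
15 | (1S,2E,4R)-4-[(tert-butyldimethylsilyl)oxy]-1-[(2R,3S)-3-ethenyl-3-methyloxiran-2-yl]-7-methyl-3-[(trimethylsilyl)methyl]octa-2,6-dien-1-ol | C=C[C@]1(C)O[C@@H]1[C@@H](O)/C=C(/C[Si](C)(C)C)[C@H](O[Si](C)(C)C(C)(C)C)CC=C(C)C | intermediate
16 | (1S,2E,4R)-1,4-bis[(tert-butyldimethylsilyl)oxy]-1-[(2R,3S)-3-ethenyl-3-methyloxiran-2-yl]-7-methyl-3-[(trimethylsilyl)methyl]octa-2,6-diene | C=C[C@]1(C)O[C@@H]1[C@@H](O[Si](C)(C)C(C)(C)C)/C=C(/C[Si](C)(C)C)[C@H](O[Si](C)(C)C(C)(C)C)CC=C(C)C | intermediate
17 | (1S,5S,6S)-6-[(tert-butyldimethylsilyl)oxy]-5-{(3R)-3-[(tert-butyldimethylsilyl)oxy]-6-methylhepta-1,5-dien-2-yl}-2-methylcyclohex-2-en-1-ol | C=C([C@@H](CC=C(C)C)O[Si](C)(C)C(C)(C)C)[C@@H]1CC=C(C)[C@H](O)[C@H]1O[Si](C)(C)C(C)(C)C | intermediate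
18 | (1R,2R,3S,4S,6S)-3-[(tert-butyldimethylsilyl)oxy]-4-{(3R)-3-[(tert-butyldimethylsilyl)oxy]-6-methylhepta-1,5-dien-2-yl}-1-methyl-7-oxabicyclo[4.1.0]heptan-2-ol | C=C([C@@H](CC=C(C)C)O[Si](C)(C)C(C)(C)C)[C@@H]1C[C@@H]2O[C@]2(C)[C@H](O)[C@H]1O[Si](C)(C)C(C)(C)C | intermediate
19 | (1S,3S,4S,6S)-3-[(tert-butyldimethylsilyl)oxy]-4-{(3R)-3-[(tert-butyldimethylsilyl)oxy]-6-methylhepta-1,5-dien-2-yl}-1-methyl-7-oxabicyclo[4.1.0]heptan-2-one | C=C([C@@H](CC=C(C)C)O[Si](C)(C)C(C)(C)C)[C@@H]1C[C@@H]2O[C@]2(C)C(=O)[C@H]1O[Si](C)(C)C(C)(C)C | intermediate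
20 | (1S,3S,4S,6S)-3-hydroxy-4-[(3R)-3-hydroxy-6-methylhepta-1,5-dien-2-yl]-1-methyl-7-oxabicyclo[4.1.0]heptan-2-one | C=C([C@@H](CC=C(C)C)O)[C@@H]1C[C@@H]2O[C@]2(C)C(=O)[C@H]1O | intermediate
21 | (1S,3S,4S,6S)-1-methyl-4-{(3R)-6-methyl-3-[(3-methylbut-2-enoyl)oxy]hepta-1,5-dien-2-yl}-2-oxo-7-oxabicyclo[4.1.0]heptan-3-yl 3-methylbut-2-enoate | C=C([C@@H](CC=C(C)C)OC(=O)C=C(C)C)[C@@H]1C[C@@H]2O[C@]2(C)C(=O)[C@H]1OC(=O)C=C(C)C | target

Total step count: 17. Longest linear sequence: 14 steps (steps 4–17, from prop-2-yn-1-ol).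

Steps most likely to fail

Step 13 (the step carrying the label). The activated oxirane may ionise and collapse by hydride shift or proton loss, or the silane may be lost by protodesilylation, before the ring closes; facial selectivity at C6 may also be low. The fallback sets out from 16 and returns at 17 and replaces carbocation chemistry by neutral π-allyl palladium chemistry. Pd2(dba)3 (zerovalent palladium) with PPh3 in THF should ionise the vinyl oxirane to a π-allylpalladium alkoxide. The alkoxide activates the silane, and intramolecular allyl–allyl coupling then joins C6 to the unsubstituted terminus C1. Both events are known reaction types (palladium-catalysed 1,4-opening of vinyl oxiranes by carbon nucleophiles; intramolecular palladium-catalysed coupling of allyl electrophiles with allylsilanes). Mild hydrolytic work-up of the O-silylated product gives 17, and no new isolable compound is involved (F0).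

Step 11. Hydride delivery may show poor facial discrimination, because the oxiranyl and alkenyl groups flanking the ketone are of similar size. The fallback sets out from 13 and returns at 15 and relies on substrate control followed by inversion. The (1R) epimer of 13, expected as the Felkin–Anh product of step 9 and separated from its epimer, is esterified under Mitsunobu conditions (PPh3, diisopropyl azodicarboxylate, 4-nitrobenzoic acid, THF, 0 °C) with inversion to (1S,2E,4R)-4-[(tert-butyldimethylsilyl)oxy]-1-[(2R,3S)-3-ethenyl-3-methyloxiran-2-yl]-7-methyl-3-[(trimethylsilyl)methyl]octa-2,6-dien-1-yl 4-nitrobenzoate F1. Methanolysis (K2CO3, MeOH, 0 °C) then gives 15.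

Step 2. The tertiary, allylic and therefore easily ionised oxirane may be opened or rearranged by the titanium alkoxide medium or during work-up, and enantio-induction with a Z-trisubstituted dienol may be incomplete. The fallback sets out from 1 and returns at 3 and inverts the order of reduction and epoxidation. The enynol is epoxidised first with the same titanium/D-(−)-tartrate system to the less ionisable [(2R,3S)-3-ethynyl-3-methyloxiran-2-yl]methanol F2. Its alkyne is then semi-hydrogenated (H2, Pd/CaCO3 poisoned with Pb(OAc)2, quinoline) to give 3.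

Further compounds
F0 | step 13 | none | none
F1 | step 11 | (1S,2E,4R)-4-[(tert-butyldimethylsilyl)oxy]-1-[(2R,3S)-3-ethenyl-3-methyloxiran-2-yl]-7-methyl-3-[(trimethylsilyl)methyl]octa-2,6-dien-1-yl 4-nitrobenzoate | C=C[C@]1(C)O[C@@H]1[C@@H](OC(=O)c2ccc(cc2)[N+](=O)[O-])/C=C(/C[Si](C)(C)C)[C@H](O[Si](C)(C)C(C)(C)C)CC=C(C)C
F2 | step 2 | [(2R,3S)-3-ethynyl-3-methyloxiran-2-yl]methanol | C#C[C@]1(C)O[C@@H]1CO
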